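The flavan C4 methine is bonded to flavonol C5, the ring A position peri to the C4 carbonyl that no Friedel–Crafts union would reach. It is also bonded to flavan C4a, whose neighbour C8a carries O1. Flavan ring C is therefore cut at O1–C2 and C3–C4 into an ortho-quinone methide and an (E)-beta-benzoyloxystyrene. One chiral Brønsted acid catalysed oxa-[4+2] cycloaddition closes ring C, brings in the second catechol ring and sets C2, C3 and C4 together. Its precursor is a racemic ortho-hydroxybenzhydrol that links C5 of the perbenzylated flavonol to a pyrogallol-derived ring. The C5 carbon is installed by ketone-directed C–H alkenylation followed by alkene cleavage.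

Key step: step 12

Assumption: precedent does not predict the sense of induction for this new alkene class, so the enantiomer of the catalyst that favours the (2R,3S,4R) series is fixed in a first screen and step 12 is written for it.

Step 1
Reactants: 1 2',3',4'-trihydroxyacetophenone (gallacetophenone)
Product: 2 3',4'-bis(benzyloxy)-2'-hydroxyacetophenone
Conditions: BnBr (2.1 equiv), K2CO3 (2.2 equiv), acetone, reflux
Reagents that add atoms: benzyl bromide, BrCc1ccccc1
Why: Williamson etherification in which the 2'-hydroxyl, held in a hydrogen bond to the acetyl carbonyl, is much less nucleophilic, so two equivalents of benzyl bromide should cap only O3' and O4'.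

Step 2
Reactants: 2 3',4'-bis(benzyloxy)-2'-hydroxyacetophenone; 3 3,4-bis(benzyloxy)benzaldehyde
Product: 4 (E)-3,4,3',4'-tetrakis(benzyloxy)-2'-hydroxychalcone
Conditions: KOH (aq), EtOH/THF, rt
Reagents that add atoms: none
Why: Claisen–Schmidt condensation of a methyl ketone with a non-enolisable aldehyde, in which E1cB dehydration should give only the (E)-enone and the benzyl ethers are inert to hydroxide.

Step 3
Reactants: 4 (E)-3,4,3',4'-tetrakis(benzyloxy)-2'-hydroxychalcone
Product: 6 7,8,3',4'-tetra-O-benzylmelanoxetin (free 3-hydroxyl), via trans-dihydroflavonol 5 (not isolated)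
Conditions: H2O2 (30% aq), NaOH (aq), MeOH/THF, 0 °C to rt
Reagents that add atoms: hydrogen peroxide, OO
Why: Algar–Flynn–Oyamada reaction, in which alkaline hydroperoxide oxygenates the enone while the 2'-phenoxide closes the pyranone at the beta carbon, 5 is dehydrogenated in the same flask, and the lack of a 6'-substituent favours the flavonol over the aurone.

Step 4
Reactants: 6 7,8,3',4'-tetra-O-benzylmelanoxetin
Product: 7 3,7,8,3',4'-penta-O-benzylmelanoxetin
Conditions: BnBr, K2CO3, DMF, 60 °C
Reagents that add atoms: benzyl bromide, BrCc1ccccc1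
Why: Williamson etherification of the acidic enolic 3-hydroxyl, which removes the last free OH and with it a chelating site for rhodium and copper before the C–H activation.

Step 5
Reactants: 7 3,7,8,3',4'-penta-O-benzylmelanoxetin; 8 methyl acrylate
Product: 9 methyl (E)-3-(3,7,8,3',4'-penta-O-benzylmelanoxetin-5-yl)acrylate
Conditions: [Cp*RhCl2]2 (2.5 mol %), AgSbF6 (10 mol %), Cu(OAc)2 (2.1 equiv), 8 (3 equiv), ClCH2CH2Cl, 100 °C
Reagents that add atoms: none
Why: Ketone-directed oxidative C–H alkenylation (Fujiwara–Moritani type) known for chromones and flavones, in which the C4 carbonyl guides cationic Cp*Rh (trivalent rhodium) into the peri C5–H bond through a five-membered rhodacycle, acrylate insertion and beta-hydride elimination give the (E)-alkene, and C6 lies out of reach of the directing group.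

Step 6
Reactants: 9 methyl (E)-3-(3,7,8,3',4'-penta-O-benzylmelanoxetin-5-yl)acrylate
Product: 11 3,7,8,3',4'-penta-O-benzylmelanoxetin-5-carbaldehyde, via syn-diol 10 (not isolated)
Conditions: OsO4 (2 mol %), NaIO4 (4 equiv), 2,6-lutidine (2 equiv), 1,4-dioxane/H2O, rt
Reagents that add atoms: osmium tetroxide, O=[Os](=O)(=O)=O; NaIO4, [Na+].[O-]I(=O)(=O)=O
Why: Lemieux–Johnson cleavage, selective because the cinnamate-type alkene is the only isolated C=C bond, the pyranone C2=C3 bond is tetrasubstituted and deactivated as a vinylogous ester, and 2,6-lutidine keeps the medium neutral.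

Step 7
Reactants: 12 2,3-dihydroxybenzaldehyde
Product: 13 2,3-bis(benzyloxy)benzaldehyde
Conditions: BnBr (2.4 equiv), K2CO3 (3 equiv), DMF, 60 °C
Reagents that add atoms: benzyl bromide, BrCc1ccccc1
Why: Williamson etherification with excess reagent in a dipolar solvent, forcing enough to alkylate the chelated 2-hydroxyl as well.

Step 8
Reactants: 13 2,3-bis(benzyloxy)benzaldehyde
Product: 15 2,3-bis(benzyloxy)phenol, via aryl formate 14 (not isolated)
Conditions: mCPBA, CH2Cl2, rt; wash (aq NaHCO3/Na2SO3), concentrate; K2CO3 (cat.), MeOH, rt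
Reagents that add atoms: mCPBA, O=C(OO)c1cccc(Cl)c1
Why: Baeyer–Villiger (Dakin-type) oxidation in which the electron-rich ortho-alkoxyaryl group migrates in preference to hydride, followed by transesterification of the labile formate 14 without purification.

Step 9
Reactants: 15 2,3-bis(benzyloxy)phenol; 11 3,7,8,3',4'-penta-O-benzylmelanoxetin-5-carbaldehyde
Product: 17 racemic [3,4-bis(benzyloxy)-2-hydroxyphenyl](3,7,8,3',4'-penta-O-benzylmelanoxetin-5-yl)methanol, via bromomagnesium phenoxide 16 (not isolated)
Conditions: 15, EtMgBr (1.0 equiv), Et2O, 0 °C; solvent exchange to toluene/CH2Cl2; 11 (0.95 equiv), 0 °C to rt; pH 7 buffer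
Reagents that add atoms: none
Why: Ortho-specific hydroxyalkylation of a magnesium phenoxide by an aromatic aldehyde, in which magnesium in a non-coordinating solvent binds both oxygen atoms and delivers the carbonyl carbon through a six-membered transition state to C6, the only open ortho position, while the new stereocentre forms as a racemate and is erased in step 12.

Step 10
Reactants: 3 3,4-bis(benzyloxy)benzaldehyde; 18 bis[(pinacolato)boryl]methane
Product: 20 (E)-2-[3,4-bis(benzyloxy)phenyl]vinylboronic acid pinacol ester, via lithiated diborylmethane 19 (not isolated)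
Conditions: 18 (1.2 equiv), LiTMP (1.2 equiv), THF, 0 °C; then 3, −78 °C to rt
Reagents that add atoms: none
Why: Boron–Wittig olefination, in which the alpha-boryl carbanion 19 adds to the aldehyde and syn elimination of the boron–oxygen pair from the less crowded adduct gives the (E)-alkenylboronate in one operation.

Step 11
Reactants: 20 (E)-2-[3,4-bis(benzyloxy)phenyl]vinylboronic acid pinacol ester
Product: 21 (E)-2-[3,4-bis(benzyloxy)phenyl]vinyl benzoate
Conditions: Cu(O2CPh)2 (2.2 equiv), Et3N (3 equiv), 4 Å MS, CH2Cl2, rt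
Reagents that add atoms: copper dibenzoate, O=C([O-])c1ccccc1.O=C([O-])c1ccccc1.[Cu+2]
Why: Chan–Lam type copper-mediated C(sp2)–O coupling of an alkenylboron reagent with a carboxylate, which runs by transmetalation to divalent copper and reductive elimination from trivalent copper with retention of the (E) geometry, the dibenzoate being chosen so that no second carboxylate competes for the alkenyl group.

Step 12
Reactants: 17 racemic ortho-hydroxybenzhydrol; 21 (E)-2-[3,4-bis(benzyloxy)phenyl]vinyl benzoate
Product: 23 (2R,3S,4R)-7,8-bis(benzyloxy)-2-[3,4-bis(benzyloxy)phenyl]-4-(3,7,8,3',4'-penta-O-benzylmelanoxetin-5-yl)chroman-3-yl benzoate, via ortho-quinone methide 22 (not isolated)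
Conditions: 3,3'-bis(2,4,6-triisopropylphenyl)-1,1'-binaphthyl-2,2'-diyl N-triflylphosphoramide (10 mol %, enantiomer chosen to give 23), 21 (1.5 equiv), 4 Å MS, toluene/CH2Cl2, −20 °C to rt
Reagents that add atoms: none
Why: Proposed new method: the strong chiral acid ionises the doubly benzylic carbinol of 17 (helped by the ortho hydroxyl and para benzyloxy group of the pyrogallol ring and by the para C8 benzyloxy group of flavonol ring A) to the ion-paired (E)-ortho-quinone methide 22, the benzoyloxy-bearing alkene carbon of 21 attacks its exocyclic carbon (C3–C4 bond) while charge builds at the para-benzyloxybenzylic carbon, and the quinone methide oxygen collapses onto that carbon (O1–C2 bond). The closest known reaction type is the chiral Brønsted acid catalysed inverse-electron-demand oxa-Diels–Alder reaction of ortho-quinone methides released from ortho-hydroxybenzhydrols with styrenes that lack a hydrogen-bond donor, supported by acid-promoted additions of (E)-propenylarenes that give 2,3-trans-3,4-trans chromans, whereas an (E)-beta-acyloxystyrene has not been shown as the two-carbon partner. Flavan ring C is the only ring closed, in an asynchronous [4+2] mode that joins the four-atom unit O1–C8a–C4a–C4 of 22 to C3–C2 of 21. The C2/C3 trans relation is carried over from the (E) alkene (and, if the addition turns stepwise, is restored by benzoate participation through a trans-dioxolanylium ion that the phenol oxygen opens with inversion), the C3/C4 trans and C2/C4 cis relations come from the transition state with the aryl group endo and the benzoyloxy group exo to the (E)-quinone methide, which leaves all three substituents equatorial, and the absolute sense (2R,3S,4R) comes from the chiral anion that shields one face of 22, the stereocentre of racemic 17 having been erased. The step needs styrene-type and not enol-ester-type regiochemistry, secured because the para-benzyloxyphenyl group stabilises the developing cation far better than an acyloxy group can, and it needs attachment at flavonol C5, secured because that C–C bond already exists in 17.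

Step 13
Reactants: 23 protected flavan-3-yl benzoate
Product: 24 (2R,3S,4R)-7,8-bis(benzyloxy)-2-[3,4-bis(benzyloxy)phenyl]-4-(3,7,8,3',4'-penta-O-benzylmelanoxetin-5-yl)chroman-3-ol
Conditions: K2CO3, MeOH/THF, rt
Reagents that add atoms: none
Why: Base-catalysed transesterification (Zemplén type) at the acyl carbon, which touches no stereocentre and is run while every phenol is still benzylated, so that neither base-induced C2 epimerisation nor air oxidation can set in.

Step 14
Reactants: 24 nona-O-benzyl flavan-3-ol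
Product: 25 CNP0395591.2
Conditions: H2 (1 atm), Pd(OH)2/C, degassed THF/MeOH, rt; filtration under argon
Reagents that add atoms: none
Why: Catalytic hydrogenolysis of the nine acyclic O-benzyl bonds, conditions under which the cyclic C2–O1 bond, the C4–aryl bonds and the flavonol C2=C3 bond of benzylated flavan-3-ols and flavonols normally persist, so that the three stereocentres are left untouched.

Compound list
1 | 2',3',4'-trihydroxyacetophenone (gallacetophenone) | CC(=O)c1ccc(O)c(O)c1O | starting material
2 | 3',4'-bis(benzyloxy)-2'-hydroxyacetophenone | CC(=O)c1ccc(OCc2ccccc2)c(OCc2ccccc2)c1O | intermediate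
3 | 3,4-bis(benzyloxy)benzaldehyde | O=Cc1ccc(OCc2ccccc2)c(OCc2ccccc2)c1 | starting material
4 | (E)-3,4,3',4'-tetrakis(benzyloxy)-2'-hydroxychalcone | O=C(/C=C/c1ccc(OCc2ccccc2)c(OCc2ccccc2)c1)c1ccc(OCc2ccccc2)c(OCc2ccccc2)c1O | intermediate
5 | trans-7,8,3',4'-tetrakis(benzyloxy)dihydroflavonol (racemic, one enantiomer drawn, not isolated) | O=C1c2ccc(OCc3ccccc3)c(OCc3ccccc3)c2O[C@H](c2ccc(OCc3ccccc3)c(OCc3ccccc3)c2)[C@H]1O | intermediate
6 | 7,8,3',4'-tetra-O-benzylmelanoxetin | O=c1c(O)c(-c2ccc(OCc3ccccc3)c(OCc3ccccc3)c2)oc2c(OCc3ccccc3)c(OCc3ccccc3)ccc12 | intermediate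
7 | 3,7,8,3',4'-penta-O-benzylmelanoxetin | O=c1c(OCc2ccccc2)c(-c2ccc(OCc3ccccc3)c(OCc3ccccc3)c2)oc2c(OCc3ccccc3)c(OCc3ccccc3)ccc12 | intermediate
8 | methyl acrylate | C=CC(=O)OC | starting material
9 | methyl (E)-3-(3,7,8,3',4'-penta-O-benzylmelanoxetin-5-yl)acrylate | COC(=O)/C=C/c1cc(OCc2ccccc2)c(OCc2ccccc2)c2oc(-c3ccc(OCc4ccccc4)c(OCc4ccccc4)c3)c(OCc3ccccc3)c(=O)c12 | intermediate
10 | methyl syn-2,3-dihydroxy-3-(penta-O-benzylmelanoxetin-5-yl)propanoate (racemic, one enantiomer drawn, not isolated) | COC(=O)[C@H](O)[C@@H](O)c1cc(OCc2ccccc2)c(OCc2ccccc2)c2oc(-c3ccc(OCc4ccccc4)c(OCc4ccccc4)c3)c(OCc3ccccc3)c(=O)c12 | intermediate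
11 | 3,7,8,3',4'-penta-O-benzylmelanoxetin-5-carbaldehyde | O=Cc1cc(OCc2ccccc2)c(OCc2ccccc2)c2oc(-c3ccc(OCc4ccccc4)c(OCc4ccccc4)c3)c(OCc3ccccc3)c(=O)c12 | intermediate
12 | 2,3-dihydroxybenzaldehyde | O=Cc1cccc(O)c1O | starting material
13 | 2,3-bis(benzyloxy)benzaldehyde | O=Cc1cccc(OCc2ccccc2)c1OCc1ccccc1 | intermediate
14 | 2,3-bis(benzyloxy)phenyl formate (not isolated) | O=COc1cccc(OCc2ccccc2)c1OCc1ccccc1 | intermediate
15 | 2,3-bis(benzyloxy)phenol | Oc1cccc(OCc2ccccc2)c1OCc1ccccc1 | intermediate
16 | bromomagnesium 2,3-bis(benzyloxy)phenoxide (not isolated) | Br[Mg]Oc1cccc(OCc2ccccc2)c1OCc1ccccc1 | intermediate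
17 | [3,4-bis(benzyloxy)-2-hydroxyphenyl](3,7,8,3',4'-penta-O-benzylmelanoxetin-5-yl)methanol (racemic) | OC(c1ccc(OCc2ccccc2)c(OCc2ccccc2)c1O)c1cc(OCc2ccccc2)c(OCc2ccccc2)c2oc(-c3ccc(OCc4ccccc4)c(OCc4ccccc4)c3)c(OCc3ccccc3)c(=O)c12 | intermediate
18 | bis[(pinacolato)boryl]methane | CC1(C)OB(CB2OC(C)(C)C(C)(C)O2)OC1(C)C | starting material
19 | lithio-bis[(pinacolato)boryl]methane (not isolated) | [Li]C(B1OC(C)(C)C(C)(C)O1)B1OC(C)(C)C(C)(C)O1 | intermediate
20 | (E)-2-[3,4-bis(benzyloxy)phenyl]vinylboronic acid pinacol ester | CC1(C)OB(/C=C/c2ccc(OCc3ccccc3)c(OCc3ccccc3)c2)OC1(C)C | intermediate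
21 | (E)-2-[3,4-bis(benzyloxy)phenyl]vinyl benzoate | O=C(O/C=C/c1ccc(OCc2ccccc2)c(OCc2ccccc2)c1)c1ccccc1 | intermediate
22 | (E)-2,3-bis(benzyloxy)-6-[(penta-O-benzylmelanoxetin-5-yl)methylidene]cyclohexa-2,4-dien-1-one (ortho-quinone methide, not isolated) | O=C1C(OCc2ccccc2)=C(OCc2ccccc2)C=C/C1=C\c1cc(OCc2ccccc2)c(OCc2ccccc2)c2oc(-c3ccc(OCc4ccccc4)c(OCc4ccccc4)c3)c(OCc3ccccc3)c(=O)c12 | intermediate
23 | (2R,3S,4R)-7,8-bis(benzyloxy)-2-[3,4-bis(benzyloxy)phenyl]-4-(penta-O-benzylmelanoxetin-5-yl)chroman-3-yl benzoate | O=c1c(OCc2ccccc2)c(-c2ccc(OCc3ccccc3)c(OCc3ccccc3)c2)oc2c(OCc3ccccc3)c(OCc3ccccc3)cc([C@@H]3c4ccc(OCc5ccccc5)c(OCc5ccccc5)c4O[C@H](c4ccc(OCc5ccccc5)c(OCc5ccccc5)c4)[C@H]3OC(=O)c3ccccc3)c12 | intermediate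
24 | (2R,3S,4R)-7,8-bis(benzyloxy)-2-[3,4-bis(benzyloxy)phenyl]-4-(penta-O-benzylmelanoxetin-5-yl)chroman-3-ol | O=c1c(OCc2ccccc2)c(-c2ccc(OCc3ccccc3)c(OCc3ccccc3)c2)oc2c(OCc3ccccc3)c(OCc3ccccc3)cc([C@@H]3c4ccc(OCc5ccccc5)c(OCc5ccccc5)c4O[C@H](c4ccc(OCc5ccccc5)c(OCc5ccccc5)c4)[C@H]3O)c12 | intermediate
25 | CNP0395591.2, (2R,3S,4R)-2-(3,4-dihydroxyphenyl)-4-[2-(3,4-dihydroxyphenyl)-3,7,8-trihydroxy-4-oxo-4H-chromen-5-yl]chromane-3,7,8-triol | O=c1c(O)c(-c2ccc(O)c(O)c2)oc2c(O)c(O)cc([C@@H]3c4ccc(O)c(O)c4O[C@H](c4ccc(O)c(O)c4)[C@H]3O)c12 | target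

Total step count: 14. Longest linear sequence: 10 (steps 1–6, 9, 12, 13, 14).

Steps most likely to fail

Step 12. Capture of the quinone methide by the acyloxy-deactivated alkene may be slow, which would let the quinone methide self-condense. The enol ester may undergo acid-induced hydrolysis or acyl transfer. Facial selectivity may be poor because the alkene offers the catalyst no hydrogen-bond donor. The fallback uses known chemistry, sets out from 3 and 17, and comes back at 24.
- Ohira–Bestmann alkynylation of 3 gives 4-ethynyl-1,2-bis(benzyloxy)benzene F1.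
- The known acid-catalysed annulation of ortho-quinone methides with arylalkynes (17, F1, catalytic Sc(OTf)3, CH2Cl2) gives the racemic 2,4-diaryl-4H-chromene F2.
- Hydroboration–oxidation of this flav-2-ene (BH3·SMe2 in slight excess at 0 °C, then NaBO3) places boron at C3. It adds H and B syn on the face opposite the C4 aryl group, which gives the 2,3-trans-3,4-trans alcohol as the racemate of 24 and its (2S,3R,4S)-enantiomer F3.
- Preparative chromatography on a chiral stationary phase then delivers 24.

Step 9. The magnesium alkoxide may ionise further and be over-alkylated by a second phenoxide. Addition to the hindered peri aldehyde may be sluggish, and ortho control may be lost if ether is not fully removed. The fallback sets out from 13 and comes back at 17.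
- Bromination para to the 3-benzyloxy group (NBS, DMF) gives 6-bromo-2,3-bis(benzyloxy)benzaldehyde F4.
- Baeyer–Villiger oxidation as in step 8 gives 6-bromo-2,3-bis(benzyloxy)phenyl formate F5.
- Methanolysis gives 6-bromo-2,3-bis(benzyloxy)phenol F6.
- Treatment with n-BuLi (2 equiv, THF, −78 °C) deprotonates the phenol and exchanges bromine for lithium to give the O,C-dilithiated phenoxide F7.
- F7 adds to aldehyde 11 at −78 °C, much faster than to the vinylogous-ester carbonyl, to give 17.

Step 11. The electron-rich alkenylboronate may undergo protodeboronation or oxidative homocoupling. Transmetalation from the pinacol ester may be slow, and the alkene geometry may erode. The fallback replaces the cross-coupling by enolate O-acylation, sets out from 3, and comes back at 21.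
- Wittig methoxymethylenation (Ph3P=CHOMe, THF) gives 4-(2-methoxyvinyl)-1,2-bis(benzyloxy)benzene F8 as an alkene mixture.
- Mild acid hydrolysis gives 3,4-bis(benzyloxy)phenylacetaldehyde F9.
- O-Benzoylation of its enolate (Bz2O, Et3N, DMAP, CH2Cl2) gives 21 together with (Z)-2-[3,4-bis(benzyloxy)phenyl]vinyl benzoate F10.
- F10 is equilibrated toward the more stable (E)-form with a thiyl radical source (PhSSPh, light), and the remainder is removed by crystallisation.

Further compounds
F1 | step 12 | 4-ethynyl-1,2-bis(benzyloxy)benzene | C#Cc1ccc(OCc2ccccc2)c(OCc2ccccc2)c1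
F2 | step 12 | racemic 7,8-bis(benzyloxy)-2-[3,4-bis(benzyloxy)phenyl]-4-(penta-O-benzylmelanoxetin-5-yl)-4H-chromene | O=c1c(OCc2ccccc2)c(-c2ccc(OCc3ccccc3)c(OCc3ccccc3)c2)oc2c(OCc3ccccc3)c(OCc3ccccc3)cc(C3C=C(c4ccc(OCc5ccccc5)c(OCc5ccccc5)c4)Oc4c(OCc5ccccc5)c(OCc5ccccc5)ccc34)c12
F3 | step 12 | (2S,3R,4S)-enantiomer of 24 | O=c1c(OCc2ccccc2)c(-c2ccc(OCc3ccccc3)c(OCc3ccccc3)c2)oc2c(OCc3ccccc3)c(OCc3ccccc3)cc([C@H]3c4ccc(OCc5ccccc5)c(OCc5ccccc5)c4O[C@@H](c4ccc(OCc5ccccc5)c(OCc5ccccc5)c4)[C@@H]3O)c12
F4 | step 9 | 6-bromo-2,3-bis(benzyloxy)benzaldehyde | O=Cc1c(Br)ccc(OCc2ccccc2)c1OCc1ccccc1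
F5 | step 9 | 6-bromo-2,3-bis(benzyloxy)phenyl formate | O=COc1c(Br)ccc(OCc2ccccc2)c1OCc1ccccc1
F6 | step 9 | 6-bromo-2,3-bis(benzyloxy)phenol | Oc1c(Br)ccc(OCc2ccccc2)c1OCc1ccccc1
F7 | step 9 | O,C-dilithiated 2,3-bis(benzyloxy)phenoxide | [Li]Oc1c([Li])ccc(OCc2ccccc2)c1OCc1ccccc1
F8 | step 11 | 4-(2-methoxyvinyl)-1,2-bis(benzyloxy)benzene (alkene mixture) | COC=Cc1ccc(OCc2ccccc2)c(OCc2ccccc2)c1
F9 | step 11 | 3,4-bis(benzyloxy)phenylacetaldehyde | O=CCc1ccc(OCc2ccccc2)c(OCc2ccccc2)c1
F10 | step 11 | (Z)-2-[3,4-bis(benzyloxy)phenyl]vinyl benzoate | O=C(O/C=C\c1ccc(OCc2ccccc2)c(OCc2ccccc2)c1)c1ccccc1
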